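**Plan**
- Retrosynthesis: the two phenols are unmasked last (MOM acetals). Ring C is then cut at C2–C3, the benzyl ether at O1–C2, the diazo group goes back to an acetyl group, and the two aryl–prenyl bonds at C6 and C8 are cut.
- Enabling feature: C2 is a benzylic CH bonded to O1 and stands 1,6 to C3, the carbon alpha to the C4 carbonyl. A carbene generated at C3 of an ortho-benzyloxyaryl ketone can therefore insert into a C2–H bond and close ring C.
- Forward order: ring A is 2,4-dihydroxyacetophenone, C-prenylated twice and MOM-protected at the future O7. Ring B is attached to the future O1 as 4-(methoxymethoxy)benzyl bromide, the acetyl group becomes the diazoketone, and ring C closes last.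
- Stereochemistry: C2 is the only stereocentre. It is set in the ring closure by a chiral dirhodium tetracarboxylate that selects one of the two enantiotopic benzylic hydrogens. The final deprotection is acidic so that base-induced opening of ring C cannot scramble C2.

Key step: step 7

Assumption: the sense of induction of Rh2(PTTL)4 in this 1,6-insertion cannot be predicted with certainty. The route is written for whichever enantiomer of the catalyst gives the 2S series; a first run settles the choice.

**Route**

Step 1
Reactants: 1 2,4-dihydroxyacetophenone; 2 prenyl bromide (1-bromo-3-methylbut-2-ene)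
Product: 3 1-[2,4-dihydroxy-3,5-bis(3-methylbut-2-en-1-yl)phenyl]ethan-1-one
Conditions: 2 (2.2 equiv), 10% aq. KOH, 0 °C → rt
Reagents that add atoms: none
Why: C-alkylation of the ambident resorcinol phenoxide in water, where the protic medium favours C- over O-attack; C3 and C5 are the only ring positions ortho/para to both oxygens, so exhaustive C-allylation should give the 3,5-diprenyl ketone, separable from mono-prenylated material that can be resubmitted.

Step 2
Reactants: 3 1-[2,4-dihydroxy-3,5-bis(3-methylbut-2-en-1-yl)phenyl]ethan-1-one
Product: 4 1-[2-hydroxy-4-(methoxymethoxy)-3,5-bis(3-methylbut-2-en-1-yl)phenyl]ethan-1-one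
Conditions: MOMCl (1.3 equiv), K2CO3, acetone, rt → 50 °C
Reagents that add atoms: chloromethyl methyl ether, COCCl
Why: Williamson-type O-alkylation that should go to O4 only, because the 2-OH is held in a hydrogen bond to the acetyl carbonyl and is far less nucleophilic.

Step 3
Reactants: 5 4-hydroxybenzyl alcohol
Product: 6 [4-(methoxymethoxy)phenyl]methanol
Conditions: MOMCl (1.05 equiv), K2CO3, acetone, 0 °C → rt
Reagents that add atoms: chloromethyl methyl ether, COCCl
Why: Chemoselective Williamson etherification, since carbonate deprotonates only the phenol and the neutral benzylic alcohol should not compete for one equivalent of the chloride at low temperature.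

Step 4
Reactants: 6 [4-(methoxymethoxy)phenyl]methanol
Product: 7 1-(bromomethyl)-4-(methoxymethoxy)benzene
Conditions: CBr4, PPh3, CH2Cl2, 0 °C; used crude at once
Reagents that add atoms: carbon tetrabromide, BrC(Br)(Br)Br
Why: Appel reaction under neutral conditions, which leaves the acid-sensitive MOM acetal intact; the electron-rich benzylic bromide is not chromatographed but taken directly into the next step.

Step 5
Reactants: 4 1-[2-hydroxy-4-(methoxymethoxy)-3,5-bis(3-methylbut-2-en-1-yl)phenyl]ethan-1-one; 7 1-(bromomethyl)-4-(methoxymethoxy)benzene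
Product: 8 1-[4-(methoxymethoxy)-2-{[4-(methoxymethoxy)phenyl]methoxy}-3,5-bis(3-methylbut-2-en-1-yl)phenyl]ethan-1-one
Conditions: 7 (1.3 equiv), K2CO3, DMF, rt → 50 °C
Reagents that add atoms: none
Why: Williamson ether synthesis with a highly reactive benzylic bromide; carbonate in DMF breaks the hydrogen bond of the chelated phenol, the only acidic OH left, and MOM acetals and prenyl groups are inert to base.

Step 6
Reactants: 8 1-[4-(methoxymethoxy)-2-{[4-(methoxymethoxy)phenyl]methoxy}-3,5-bis(3-methylbut-2-en-1-yl)phenyl]ethan-1-one
Product: 10 2-diazo-1-[4-(methoxymethoxy)-2-{[4-(methoxymethoxy)phenyl]methoxy}-3,5-bis(3-methylbut-2-en-1-yl)phenyl]ethan-1-one, via trifluoroacetyl ketone 9 (not isolated)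
Conditions: LiN(SiMe3)2, THF, −78 °C; CF3CO2CH2CF3; aq. HCl work-up; then MsN3, Et3N, H2O, MeCN, rt
Reagents that add atoms: methanesulfonyl azide, CS(=O)(=O)N=[N+]=[N-]; 2,2,2-trifluoroethyl trifluoroacetate, O=C(OCC(F)(F)F)C(F)(F)F (its trifluoroacetyl group appears only in 9)
Why: Deacylative Regitz-type diazo transfer, in which Claisen condensation of the lithium enolate with the trifluoroacetate activates the methyl ketone as a 1,3-diketone, the sulfonyl azide delivers N2 and the trifluoroacetyl group leaves as the N-sulfonyl amide; acetals, alkenes and the benzyl ether are untouched.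

Step 7
Reactants: 10 2-diazo-1-[4-(methoxymethoxy)-2-{[4-(methoxymethoxy)phenyl]methoxy}-3,5-bis(3-methylbut-2-en-1-yl)phenyl]ethan-1-one
Product: 11 (2S)-7-(methoxymethoxy)-2-[4-(methoxymethoxy)phenyl]-6,8-bis(3-methylbut-2-en-1-yl)-2,3-dihydro-4H-chromen-4-one
Conditions: dirhodium tetrakis[N-phthaloyl-tert-leucinate], Rh2(PTTL)4 (2 mol %, using the enantiomer that gives 2S), CH2Cl2, 4 Å MS, 0 °C, slow addition of 10 at high dilution
Reagents that add atoms: none
Why: Loss of N2 from 10 on the dirhodium core gives an electrophilic rhodium carbene at the future C3, which inserts through a concerted, asynchronous three-centre transition state with hydride-transfer character into a benzylic C–H bond of the O1–CH2Ar group and so forms the C2–C3 bond; the closest known reaction type is the chiral dirhodium tetracarboxylate-catalysed C–H insertion of ortho-alkoxyaryl diazoketones to chroman-4-ones. Ring C closes as a six-membered ring by 1,6-insertion (carbene carbon, C4, C4a, C8a, O1, C2), and since the 1,5-position is the ether oxygen itself no five-membered C–H insertion can compete. The new stereocentre C2 is controlled by the catalyst alone: the phthalimido walls of the tert-leucinate ligands differentiate the two enantiotopic benzylic hydrogens, and because insertion proceeds with retention the hydrogen selected fixes the 2S configuration. The step needs C–H insertion to win over attack of the carbene on the O1 lone pair (oxonium ylide, then Stevens 1,2-benzyl shift to a 2-benzylbenzofuran-3-one) and over reaction with the prenyl alkenes. The C–H bond is doubly activated by O1 and by the 4-alkoxyphenyl ring, the bulky carboxylate catalyst is of the type that favours insertion, and both prenyl groups are meta to the acyl carbon so that no strain-free intramolecular cyclopropanation or allylic insertion is available. Slow addition at high dilution should suppress carbene dimerisation and intermolecular cyclopropanation.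

Step 8
Reactants: 11 (2S)-7-(methoxymethoxy)-2-[4-(methoxymethoxy)phenyl]-6,8-bis(3-methylbut-2-en-1-yl)-2,3-dihydro-4H-chromen-4-one
Product: 12 (2S)-7-hydroxy-2-(4-hydroxyphenyl)-6,8-bis(3-methylbut-2-en-1-yl)-2,3-dihydro-4H-chromen-4-one
Conditions: 3 M aq. HCl, MeOH, rt → 40 °C
Reagents that add atoms: none
Why: Acid-catalysed acetal solvolysis (transacetalisation to methanol) frees both phenols in one operation; acid is chosen because base would open ring C by retro-oxa-Michael reaction and racemise C2, and the mild temperature should spare the prenyl groups from cyclising onto the 7-OH.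

**Compound list**
1 | 2,4-dihydroxyacetophenone | CC(=O)c1ccc(O)cc1O | starting material
2 | prenyl bromide (1-bromo-3-methylbut-2-ene) | CC(C)=CCBr | starting material
3 | 1-[2,4-dihydroxy-3,5-bis(3-methylbut-2-en-1-yl)phenyl]ethan-1-one | CC(=O)c1cc(CC=C(C)C)c(O)c(CC=C(C)C)c1O | intermediate
4 | 1-[2-hydroxy-4-(methoxymethoxy)-3,5-bis(3-methylbut-2-en-1-yl)phenyl]ethan-1-one | CC(=O)c1cc(CC=C(C)C)c(OCOC)c(CC=C(C)C)c1O | intermediate
5 | 4-hydroxybenzyl alcohol | OCc1ccc(O)cc1 | starting material
6 | [4-(methoxymethoxy)phenyl]methanol | COCOc1ccc(CO)cc1 | intermediate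
7 | 1-(bromomethyl)-4-(methoxymethoxy)benzene | COCOc1ccc(CBr)cc1 | intermediate
8 | 1-[4-(methoxymethoxy)-2-{[4-(methoxymethoxy)phenyl]methoxy}-3,5-bis(3-methylbut-2-en-1-yl)phenyl]ethan-1-one | CC(=O)c1cc(CC=C(C)C)c(OCOC)c(CC=C(C)C)c1OCc1ccc(OCOC)cc1 | intermediate
9 | 4,4,4-trifluoro-1-[4-(methoxymethoxy)-2-{[4-(methoxymethoxy)phenyl]methoxy}-3,5-bis(3-methylbut-2-en-1-yl)phenyl]butane-1,3-dione | O=C(CC(=O)C(F)(F)F)c1cc(CC=C(C)C)c(OCOC)c(CC=C(C)C)c1OCc1ccc(OCOC)cc1 | intermediate (not isolated)
10 | 2-diazo-1-[4-(methoxymethoxy)-2-{[4-(methoxymethoxy)phenyl]methoxy}-3,5-bis(3-methylbut-2-en-1-yl)phenyl]ethan-1-one | [N-]=[N+]=CC(=O)c1cc(CC=C(C)C)c(OCOC)c(CC=C(C)C)c1OCc1ccc(OCOC)cc1 | intermediate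
11 | (2S)-7-(methoxymethoxy)-2-[4-(methoxymethoxy)phenyl]-6,8-bis(3-methylbut-2-en-1-yl)-2,3-dihydro-4H-chromen-4-one | CC(C)=CCc1cc2c(c(CC=C(C)C)c1OCOC)O[C@H](c1ccc(OCOC)cc1)CC2=O | intermediate
12 | (2S)-7-hydroxy-2-(4-hydroxyphenyl)-6,8-bis(3-methylbut-2-en-1-yl)-2,3-dihydro-4H-chromen-4-one | CC(C)=CCc1cc2c(c(CC=C(C)C)c1O)O[C@H](c1ccc(O)cc1)CC2=O | target

**Step count**
Total: 8 steps. Longest linear sequence: 6 steps (1, 2, 5, 6, 7, 8; the branch 3, 4 joins at step 5).

**Steps most likely to fail**

Step 7. The carbene may attack the O1 lone pair instead of the C–H bond, and 1,2-migration of the electron-rich benzyl group would then lead into the benzofuranone manifold. In addition, a diazoketone without an alpha substituent may be discriminated only weakly between the two enantiotopic hydrogens, giving low enantioselectivity.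

The fallback sets out from 4 and comes back at 11, forming the C2–aryl bond instead of C2–C3. Ketone 4 is condensed with N,N-dimethylformamide dimethyl acetal (toluene, 90 °C) to the enaminone (E)-3-(dimethylamino)-1-[2-hydroxy-4-(methoxymethoxy)-3,5-bis(3-methylbut-2-en-1-yl)phenyl]prop-2-en-1-one F1. Warming F1 in acetic acid should close it with loss of dimethylamine to the chromone 7-(methoxymethoxy)-6,8-bis(3-methylbut-2-en-1-yl)-4H-chromen-4-one F2. Asymmetric 1,4-addition of 4-(methoxymethoxy)phenylboronic acid to F2, catalysed by monovalent rhodium from [RhOH(cod)]2 and an electron-poor axially chiral biaryl diphosphine in toluene/water at rt, should then give 11. This is a known way to enantioenriched flavanones, and the ligand antipode is chosen for 2S.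

Step 1. Under- and over-alkylation, competing O-alkylation and geminal dialkylation at C3 may leave little of the 3,5-diprenyl compound.

The fallback sets out from 1 and comes back at 4, replacing phenoxide alkylation by halogenation and cross-coupling. Iodination of 1 with I2/HIO3 in aqueous ethanol should give 1-(2,4-dihydroxy-3,5-diiodophenyl)ethan-1-one F3. MOMCl/K2CO3 in acetone then protects the non-chelated 4-OH to give 1-[2-hydroxy-3,5-diiodo-4-(methoxymethoxy)phenyl]ethan-1-one F4. A double Stille coupling of F4 with tributyl(3-methylbut-2-en-1-yl)stannane, using the zerovalent palladium catalyst Pd(PPh3)4 in DMF at 90 °C, should place both prenyl groups regiospecifically with linear attachment and give 4.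

Step 8. Protic acid may ionise the C2–O1 bond, which is benzylic and para-oxygenated, and so erode the enantiomeric purity. It may also promote addition of the freed 7-OH to a neighbouring prenyl alkene, closing a chroman ring.

The fallback sets out from 11 and comes back at 12 without protic acid. Treatment with TMSOTf and 2,2'-bipyridyl in MeCN at 0 °C exchanges the aryl MOM acetals for silyl ethers through a bipyridinium salt. This should give (2S)-6,8-bis(3-methylbut-2-en-1-yl)-7-(trimethylsilyloxy)-2-[4-(trimethylsilyloxy)phenyl]-2,3-dihydro-4H-chromen-4-one F5, whose labile silyl ethers are hydrolysed with water at neutral pH to 12.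

**Further compounds**
F1 | step 7 | (E)-3-(dimethylamino)-1-[2-hydroxy-4-(methoxymethoxy)-3,5-bis(3-methylbut-2-en-1-yl)phenyl]prop-2-en-1-one | CN(C)/C=C/C(=O)c1cc(CC=C(C)C)c(OCOC)c(CC=C(C)C)c1O
F2 | step 7 | 7-(methoxymethoxy)-6,8-bis(3-methylbut-2-en-1-yl)-4H-chromen-4-one | O=c1ccoc2c(CC=C(C)C)c(OCOC)c(CC=C(C)C)cc12
F3 | step 1 | 1-(2,4-dihydroxy-3,5-diiodophenyl)ethan-1-one | CC(=O)c1cc(I)c(O)c(I)c1O
F4 | step 1 | 1-[2-hydroxy-3,5-diiodo-4-(methoxymethoxy)phenyl]ethan-1-one | CC(=O)c1cc(I)c(OCOC)c(I)c1O
F5 | step 8 | (2S)-6,8-bis(3-methylbut-2-en-1-yl)-7-(trimethylsilyloxy)-2-[4-(trimethylsilyloxy)phenyl]-2,3-dihydro-4H-chromen-4-one | CC(C)=CCc1cc2c(c(CC=C(C)C)c1O[Si](C)(C)C)O[C@H](c1ccc(O[Si](C)(C)C)cc1)CC2=O
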